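The retrosynthesis masks the C7 hydroxyl as a tert-butyl ether, opens ring C at O1–C2 to an o-hydroxyaryl ynone, and takes the C4 carbonyl back to a silyl-protected carbinol.
Ring A is then cut at C5–C6, C4a–C8a and C8–C8a into an alkenyl(methoxy)carbene chromium complex (C6, C7, C8), one of its CO ligands (C8a) and the terminal alkyne of a skipped diyne (C5, C4a). Ring B is bought.
Enabling feature: on ring A the oxygen at C8a (O1) lies para to the C6 methoxy group, and the C4 chain sits at C4a, ortho to that oxygen. This is a 4-methoxyphenol with its bulky substituent next to OH, as a carbene/alkyne/CO benzannulation gives. The C7 oxygen comes from the α-alkoxy group of the vinyl unit.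
Forward: the carbene complex (one step) and the diyne (three steps) are made separately and joined to build ring A, followed by desilylation, oxidation, amine-mediated closure of ring C and acid deprotection.
Stereochemistry: the target has no stereocentre. The only one on the way (the C4 carbinol) is carried racemic and disappears on oxidation.

Key step: step 5

Assumption: tert-butyl vinyl ether, Cr(CO)6, 5-ethynyl-1,2,3-trimethoxybenzene and ethynylmagnesium bromide (THF solution) are taken as purchasable.

Step 1
Reactants: 1 tert-butyl vinyl ether; 2 chromium hexacarbonyl, Cr(CO)6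
Product: 5 pentacarbonyl[(1-tert-butoxyvinyl)(methoxy)carbene]chromium, via 1-tert-butoxyvinyllithium 3 (not isolated), via lithium pentacarbonyl(2-tert-butoxyacryloyl)chromate 4 (not isolated)
Conditions: 1 (1.3 equiv), t-BuLi, THF–pentane, −78 → 0 °C; Cr(CO)6, Et2O, 0 °C → rt; evaporate; Me3OBF4, CH2Cl2, 0 °C → rt; aq NaHCO3
Reagents that add atoms: trimethyloxonium tetrafluoroborate, C[O+](C)C.F[B-](F)(F)F
Why: α-Deprotonation of an alkyl vinyl ether with t-BuLi, addition of the vinyllithium to a CO ligand of Cr(CO)6 and O-methylation of the acylate with a hard oxonium salt is the standard Fischer carbene complex synthesis, and the slight excess of 1 leaves no t-BuLi to attack the metal carbonyl.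

Step 2
Reactants: 6 5-ethynyl-1,2,3-trimethoxybenzene
Product: 9 3-(3,4,5-trimethoxyphenyl)prop-2-ynal, via lithium (3,4,5-trimethoxyphenyl)acetylide 7 (not isolated), via lithium 1-(dimethylamino)-3-(3,4,5-trimethoxyphenyl)prop-2-yn-1-olate 8 (not isolated)
Conditions: n-BuLi, THF, −78 °C; DMF, −78 → 0 °C; reverse quench into aq KH2PO4/MTBE, 0 °C
Reagents that add atoms: N,N-dimethylformamide, CN(C)C=O
Why: Formylation of a lithium acetylide with DMF (Bouveault-type aldehyde synthesis) stops at the stable hemiaminal alkoxide, and the reverse quench into acidic phosphate protonates the released dimethylamine before it can add to the ynal.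

Step 3
Reactants: 9 3-(3,4,5-trimethoxyphenyl)prop-2-ynal; 10 ethynylmagnesium bromide
Product: 12 1-(3,4,5-trimethoxyphenyl)penta-1,4-diyn-3-ol (racemic), via bromomagnesium 1-(3,4,5-trimethoxyphenyl)penta-1,4-diyn-3-olate 11 (not isolated)
Conditions: THF, −78 → 0 °C; aq NH4Cl
Reagents that add atoms: none
Why: Grignard 1,2-addition of an alkynyl nucleophile to an ynal is fast and clean at low temperature, and the new carbinol centre is formed without control as a racemate, which is harmless because it later becomes the C4 carbonyl carbon.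

Step 4
Reactants: 12 1-(3,4,5-trimethoxyphenyl)penta-1,4-diyn-3-ol (racemic)
Product: 13 tert-butyl(dimethyl){[1-(3,4,5-trimethoxyphenyl)penta-1,4-diyn-3-yl]oxy}silane (racemic)
Conditions: TBSCl, imidazole, DMF, 0 °C → rt
Reagents that add atoms: tert-butyldimethylsilyl chloride, CC(C)(C)[Si](C)(C)Cl
Why: Imidazole-promoted O-silylation of a secondary alcohol is mild enough for the base-sensitive skipped diynol, removes the free OH that could trap a ketene intermediate, and adds the bulk that steers the alkyne orientation in the next step.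

Step 5
Reactants: 5 pentacarbonyl[(1-tert-butoxyvinyl)(methoxy)carbene]chromium; 13 tert-butyl(dimethyl){[1-(3,4,5-trimethoxyphenyl)penta-1,4-diyn-3-yl]oxy}silane (racemic)
Product: 15 5-tert-butoxy-2-[1-(tert-butyldimethylsilyloxy)-3-(3,4,5-trimethoxyphenyl)prop-2-ynyl]-4-methoxyphenol (racemic), via Cr(CO)3-complexed phenol 14 (not isolated)
Conditions: 13 (1.3 equiv), THF (0.1 M), Ar, 50 °C; then air, Et2O–CH2Cl2, rt
Reagents that add atoms: none
Why: Thermal loss of one cis CO ligand from 5 lets the terminal alkyne of 13 coordinate and insert into the Cr=C bond, its CH carbon (C5) bonding to the carbene carbon (C6), and migration of a CO ligand onto the new vinylcarbene carbon (C4a) gives a chromium-bound dienylketene whose ketene carbon is C8a. Ring A, the only ring formed, closes by six-electron electrocyclisation of this dienylketene (C8a onto the vinyl CH2, C8), and enolisation of the cyclohexadienone gives complex 14, which air demetalates to 15 with methyl ether, tert-butyl ether and free phenol already differentiated. The closest known reaction type is the Dötz benzannulation of α-alkoxyalkenyl (for instance dihydropyranyl) methoxycarbene complexes of zerovalent chromium with terminal alkynes, propargylic silyl ethers included. No stereocentre is created, since the carbinol carbon of 13 is a racemic spectator and the diastereomeric planar-chiral forms of 14 merge into one compound on loss of Cr(CO)3. Regioselectivity is needed and is steric in origin, because hydrogen takes the internal position of the η3-vinylcarbene intermediate, where a larger group would clash with a CO ligand, so the branched CH(OTBS)(alkynyl) chain sits on the new carbene carbon and ends next to the CO-derived C8a. Chemoselectivity between the two alkynes is needed as well and rests on the faster binding of the unhindered terminal alkyne, on keeping 5 as the limiting partner, and on the one-carbon tether, which would force a three- or four-membered ring if the aryl alkyne tried to intercept the vinylcarbene.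

Step 6
Reactants: 15 5-tert-butoxy-2-[1-(tert-butyldimethylsilyloxy)-3-(3,4,5-trimethoxyphenyl)prop-2-ynyl]-4-methoxyphenol (racemic)
Product: 16 5-tert-butoxy-2-[1-hydroxy-3-(3,4,5-trimethoxyphenyl)prop-2-ynyl]-4-methoxyphenol (racemic)
Conditions: Bu4NF, AcOH (1:1), THF, 0 °C → rt; product used without storage
Reagents that add atoms: none
Why: Fluoride-mediated cleavage of the Si–O bond (desilylation) leaves the aryl tert-butyl ether untouched, and the AcOH buffer keeps phenoxide and alkoxide levels low, so neither attack of the phenol on the alkyne nor quinone methide formation is expected.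

Step 7
Reactants: 16 5-tert-butoxy-2-[1-hydroxy-3-(3,4,5-trimethoxyphenyl)prop-2-ynyl]-4-methoxyphenol (racemic)
Product: 17 1-(4-tert-butoxy-2-hydroxy-5-methoxyphenyl)-3-(3,4,5-trimethoxyphenyl)prop-2-yn-1-one
Conditions: activated MnO2 (excess), CH2Cl2, 0 °C → rt
Reagents that add atoms: none
Why: Heterogeneous MnO2 oxidation selects activated alcohols, and this carbinol is both benzylic and propargylic, so it should be consumed before the phenol ring is touched, after which the phenol is deactivated by conjugation with and hydrogen bonding to the new carbonyl group.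

Step 8
Reactants: 17 1-(4-tert-butoxy-2-hydroxy-5-methoxyphenyl)-3-(3,4,5-trimethoxyphenyl)prop-2-yn-1-one
Product: 19 7-tert-butoxy-6-methoxy-2-(3,4,5-trimethoxyphenyl)-4H-chromen-4-one, via (E)-β-diethylamino enaminone 18 (not isolated)
Conditions: Et2NH (3 equiv), EtOH, rt → 60 °C
Reagents that add atoms: none
Why: Aza-Michael addition of Et2NH to the ynone gives enaminone 18, whose β-carbon is the only electrophilic site left, so the phenol closes ring C by 6-endo-trig addition–elimination with release of the amine and the 5-exo path to the aurone is shut off.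

Step 9
Reactants: 19 7-tert-butoxy-6-methoxy-2-(3,4,5-trimethoxyphenyl)-4H-chromen-4-one
Product: 20 prosogerin D, 7-hydroxy-6-methoxy-2-(3,4,5-trimethoxyphenyl)-4H-chromen-4-one
Conditions: CF3CO2H, CH2Cl2, 0 °C → rt
Reagents that add atoms: none
Why: Acidolysis of an aryl tert-butyl ether (loss of the tert-butyl cation as isobutene) is fast in CF3CO2H, whereas the four aryl methyl ethers and the γ-pyrone are inert and the carbonyl-deactivated ring A resists tert-butylation.

Compound list
1 | tert-butyl vinyl ether | C=COC(C)(C)C | starting material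
2 | chromium hexacarbonyl, Cr(CO)6 | [Cr].[C-]#[O+].[C-]#[O+].[C-]#[O+].[C-]#[O+].[C-]#[O+].[C-]#[O+] | starting material
3 | 1-tert-butoxyvinyllithium | [Li]C(=C)OC(C)(C)C | intermediate
4 | lithium pentacarbonyl(2-tert-butoxyacryloyl)chromate | [Li+].[O-]C(=[Cr])C(=C)OC(C)(C)C.[C-]#[O+].[C-]#[O+].[C-]#[O+].[C-]#[O+].[C-]#[O+] | intermediate
5 | pentacarbonyl[(1-tert-butoxyvinyl)(methoxy)carbene]chromium | COC(=[Cr])C(=C)OC(C)(C)C.[C-]#[O+].[C-]#[O+].[C-]#[O+].[C-]#[O+].[C-]#[O+] | intermediate
6 | 5-ethynyl-1,2,3-trimethoxybenzene | C#Cc1cc(OC)c(OC)c(OC)c1 | starting material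
7 | lithium (3,4,5-trimethoxyphenyl)acetylide | [Li]C#Cc1cc(OC)c(OC)c(OC)c1 | intermediate
8 | lithium 1-(dimethylamino)-3-(3,4,5-trimethoxyphenyl)prop-2-yn-1-olate (racemic) | [Li+].[O-]C(N(C)C)C#Cc1cc(OC)c(OC)c(OC)c1 | intermediate
9 | 3-(3,4,5-trimethoxyphenyl)prop-2-ynal | O=CC#Cc1cc(OC)c(OC)c(OC)c1 | intermediate
10 | ethynylmagnesium bromide | C#C[Mg]Br | starting material
11 | bromomagnesium 1-(3,4,5-trimethoxyphenyl)penta-1,4-diyn-3-olate (racemic) | C#CC(O[Mg]Br)C#Cc1cc(OC)c(OC)c(OC)c1 | intermediate
12 | 1-(3,4,5-trimethoxyphenyl)penta-1,4-diyn-3-ol (racemic) | C#CC(O)C#Cc1cc(OC)c(OC)c(OC)c1 | intermediate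
13 | tert-butyl(dimethyl){[1-(3,4,5-trimethoxyphenyl)penta-1,4-diyn-3-yl]oxy}silane (racemic) | C#CC(O[Si](C)(C)C(C)(C)C)C#Cc1cc(OC)c(OC)c(OC)c1 | intermediate
14 | tricarbonylchromium η6 complex of phenol 15 on ring A (racemic, mixture of diastereomers) | COc1cc(C(O[Si](C)(C)C(C)(C)C)C#Cc2cc(OC)c(OC)c(OC)c2)c(O)cc1OC(C)(C)C.[Cr].[C-]#[O+].[C-]#[O+].[C-]#[O+] | intermediate
15 | 5-tert-butoxy-2-[1-(tert-butyldimethylsilyloxy)-3-(3,4,5-trimethoxyphenyl)prop-2-ynyl]-4-methoxyphenol (racemic) | COc1cc(C(O[Si](C)(C)C(C)(C)C)C#Cc2cc(OC)c(OC)c(OC)c2)c(O)cc1OC(C)(C)C | intermediate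
16 | 5-tert-butoxy-2-[1-hydroxy-3-(3,4,5-trimethoxyphenyl)prop-2-ynyl]-4-methoxyphenol (racemic) | COc1cc(C(O)C#Cc2cc(OC)c(OC)c(OC)c2)c(O)cc1OC(C)(C)C | intermediate
17 | 1-(4-tert-butoxy-2-hydroxy-5-methoxyphenyl)-3-(3,4,5-trimethoxyphenyl)prop-2-yn-1-one | COc1cc(C(=O)C#Cc2cc(OC)c(OC)c(OC)c2)c(O)cc1OC(C)(C)C | intermediate
18 | (E)-1-(4-tert-butoxy-2-hydroxy-5-methoxyphenyl)-3-(diethylamino)-3-(3,4,5-trimethoxyphenyl)prop-2-en-1-one | CCN(CC)/C(c1cc(OC)c(OC)c(OC)c1)=C/C(=O)c1cc(OC)c(OC(C)(C)C)cc1O | intermediate
19 | 7-tert-butoxy-6-methoxy-2-(3,4,5-trimethoxyphenyl)-4H-chromen-4-one | COc1cc2c(=O)cc(-c3cc(OC)c(OC)c(OC)c3)oc2cc1OC(C)(C)C | intermediate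
20 | prosogerin D, 7-hydroxy-6-methoxy-2-(3,4,5-trimethoxyphenyl)-4H-chromen-4-one | COc1cc2c(=O)cc(-c3cc(OC)c(OC)c(OC)c3)oc2cc1O | target

Total step count: 9. Longest linear sequence: 8 steps (6 → 9 → 12 → 13 → 15 → 16 → 17 → 19 → 20).

Steps most likely to fail

**1. Step 5.**
- Risk: the internal aryl alkyne may compete for the unsaturated chromium centre, the skipped diyne may isomerise or oligomerise on the metal, or the vinylcarbene intermediate may leak into products without CO insertion. Any of these would make phenol formation inefficient.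
- Fallback: the second alkyne is taken out of the ring-forming event and attached afterwards.
- Setting out from 5, the same benzannulation is run with commercial 3,3-diethoxyprop-1-yne (THF, 50 °C). It passes through the Cr(CO)3-complexed acetal phenol F1 and, after exposure to air, gives 5-tert-butoxy-2-(diethoxymethyl)-4-methoxyphenol F2.
- Pyridinium p-toluenesulfonate in wet acetone frees 4-tert-butoxy-2-hydroxy-5-methoxybenzaldehyde F3.
- Lithium acetylide 7 (2.2 equiv, generated from 6 as in step 2) is added in THF at −78 → 0 °C to give the dilithium phenoxide alkoxide F4. Aqueous NH4Cl turns it into diol 16, where the route is rejoined.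

**2. Step 1.**
- Risk: slow or incomplete α-deprotonation of the hindered vinyl ether would leave t-BuLi free to attack Cr(CO)6 itself, and solvent cleavage competes on warming.
- Fallback: metalation is separated from carbene assembly by way of a storable stannane.
- Setting out from 1, the n-BuLi/KOt-Bu superbase (THF, −78 °C) gives 1-tert-butoxyvinylpotassium F5.
- Bu3SnCl traps it as tributyl(1-tert-butoxyvinyl)stannane F6, which is purified by distillation.
- Tin–lithium exchange with one equivalent of n-BuLi (THF, −78 °C) then delivers 3 free of excess base. The route is rejoined at 3 with the addition to Cr(CO)6.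

**3. Step 7.**
- Risk: oxidation of the electron-rich hydroquinone monoether nucleus (quinone formation, oxidative coupling) and ionisation of the doubly activated carbinol may compete with oxidation of the alcohol.
- Fallback: the phenol is masked before the carbinol is unveiled.
- Setting out from 15, chloromethyl methyl ether and i-Pr2NEt in CH2Cl2 give the methoxymethyl ether of 15 F7.
- Bu4NF/AcOH gives 1-[4-tert-butoxy-5-methoxy-2-(methoxymethoxy)phenyl]-3-(3,4,5-trimethoxyphenyl)prop-2-yn-1-ol F8.
- MnO2 in CH2Cl2 gives 1-[4-tert-butoxy-5-methoxy-2-(methoxymethoxy)phenyl]-3-(3,4,5-trimethoxyphenyl)prop-2-yn-1-one F9.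
- CF3CO2H in wet CH2Cl2 strips the acetal and the tert-butyl ether together to give 1-(2,4-dihydroxy-5-methoxyphenyl)-3-(3,4,5-trimethoxyphenyl)prop-2-yn-1-one F10.
- Et2NH in warm EtOH closes ring C through the (E)-β-diethylamino enaminone F11, as in step 8. The route is rejoined at the target 20.

Further compounds
F1 | step 5 | tricarbonylchromium η6 complex of 5-tert-butoxy-2-(diethoxymethyl)-4-methoxyphenol (racemic) | CCOC(OCC)c1cc(OC)c(OC(C)(C)C)cc1O.[Cr].[C-]#[O+].[C-]#[O+].[C-]#[O+]
F2 | step 5 | 5-tert-butoxy-2-(diethoxymethyl)-4-methoxyphenol | CCOC(OCC)c1cc(OC)c(OC(C)(C)C)cc1O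
F3 | step 5 | 4-tert-butoxy-2-hydroxy-5-methoxybenzaldehyde | O=Cc1cc(OC)c(OC(C)(C)C)cc1O
F4 | step 5 | dilithium salt (phenoxide and alkoxide) of diol 16 (racemic) | [Li+].[Li+].[O-]C(C#Cc1cc(OC)c(OC)c(OC)c1)c1cc(OC)c(OC(C)(C)C)cc1[O-]
F5 | step 1 | 1-tert-butoxyvinylpotassium | [K]C(=C)OC(C)(C)C
F6 | step 1 | tributyl(1-tert-butoxyvinyl)stannane | C=C(OC(C)(C)C)[Sn](CCCC)(CCCC)CCCC
F7 | step 7 | tert-butyl{1-[4-tert-butoxy-5-methoxy-2-(methoxymethoxy)phenyl]-3-(3,4,5-trimethoxyphenyl)prop-2-ynyloxy}dimethylsilane (racemic) | COCOc1cc(OC(C)(C)C)c(OC)cc1C(O[Si](C)(C)C(C)(C)C)C#Cc1cc(OC)c(OC)c(OC)c1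
F8 | step 7 | 1-[4-tert-butoxy-5-methoxy-2-(methoxymethoxy)phenyl]-3-(3,4,5-trimethoxyphenyl)prop-2-yn-1-ol (racemic) | COCOc1cc(OC(C)(C)C)c(OC)cc1C(O)C#Cc1cc(OC)c(OC)c(OC)c1
F9 | step 7 | 1-[4-tert-butoxy-5-methoxy-2-(methoxymethoxy)phenyl]-3-(3,4,5-trimethoxyphenyl)prop-2-yn-1-one | COCOc1cc(OC(C)(C)C)c(OC)cc1C(=O)C#Cc1cc(OC)c(OC)c(OC)c1
F10 | step 7 | 1-(2,4-dihydroxy-5-methoxyphenyl)-3-(3,4,5-trimethoxyphenyl)prop-2-yn-1-one | COc1cc(C(=O)C#Cc2cc(OC)c(OC)c(OC)c2)c(O)cc1O
F11 | step 7 | (E)-3-(diethylamino)-1-(2,4-dihydroxy-5-methoxyphenyl)-3-(3,4,5-trimethoxyphenyl)prop-2-en-1-one | CCN(CC)/C(c1cc(OC)c(OC)c(OC)c1)=C/C(=O)c1cc(OC)c(O)cc1O
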